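## Retrosynthetic overview

- The target is a C2-symmetric dimer. A 16-membered carbocycle (ring M: C1, C9a, C9 and a pentamethylene arm, twice) carries two quinolizidin-2-ones, each with ring A (N5/C4/C3/C2/C1/C9a, the piperidone) and ring B (N5/C6/C7/C8/C9/C9a, the piperidine).
- Enabling feature: in ring B, C6 is an unsubstituted CH2 between N5 and C7, and C7–C8–C9–C9a is a four-carbon run whose end C9a is bonded to N5 and tied back to it through C1–C2–C3–C4. Ring B at the 8,9-dehydro level is therefore the [4+2] adduct of an N5=C6 methyleneiminium ion (formaldehyde carbon) with a C7=C8–C9=C9a diene, and ring A is the tether ring.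
- Key disconnection, done on both halves at once: a double intramolecular iminium Diels–Alder reaction of a macrocyclic bis(dienylamine) with formaldehyde closes ring B through C6–C7 and ring A through N5–C9a. Four rings and both C9a centers form in one operation. Hydrogenation of C8=C9 (sets C9) and oxidation of the C2 carbinols finish the synthesis.
- Ring M is made first, by head-to-tail Horner–Wadsworth–Emmons cyclodimerization of an aldehyde–phosphonate monomer to an (E,E)-bis-enoate; the esters become the vinyl groups (C8=C7) of the dienes.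
- Stereochemistry: C1 from an Evans syn-aldol reaction, C3 from (S)-3-amino-2-methylpropanoic acid; C1 relays to C9a (allylic strain in the cycloaddition) and C9a/C1 to C9 (hydrogenation). Ring order: M, then A and B of both halves together.

Key step: step 14

Remark on the chemistry: locants C1–C9a refer to each quinolizidin-2-one half, in which the target is (1R,3S,9S,9aR); the four starting materials 1, 4, 5 and 12 are taken as commercial.

## Route

Step 1
Reactants: 1 (2S)-3-[(tert-butoxycarbonyl)amino]-2-methylpropanoic acid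
Product: 2 tert-butyl N-[(2S)-3-hydroxy-2-methylpropyl]carbamate
Conditions: BH3·SMe2, THF, 0 °C → rt; MeOH quench
Reagents that add atoms: none
Why: Borane reduction of a carboxylic acid is chemoselective over the carbamate, and the C3 methyl stereocenter taken from the chiral pool is not touched.

Step 2
Reactants: 2 tert-butyl N-[(2S)-3-hydroxy-2-methylpropyl]carbamate
Product: 3 tert-butyl N-[(2S)-2-methyl-3-oxopropyl]carbamate
Conditions: Dess–Martin periodinane, CH2Cl2, 0 °C → rt; used crude
Reagents that add atoms: none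
Why: Dess–Martin oxidation gives the α-branched aldehyde without base, so the future C3 center should keep its configuration if 3 is used at once.

Step 3
Reactants: 4 7-bromoheptanoic acid; 5 (4S)-4-benzyl-1,3-oxazolidin-2-one
Product: 7 (4S)-4-benzyl-3-(7-bromoheptanoyl)-1,3-oxazolidin-2-one, via mixed pivalic anhydride 6 (not isolated)
Conditions: PivCl, Et3N, THF, −20 °C; then 5, LiCl, rt
Reagents that add atoms: none
Why: N-Acylation of the oxazolidinone through the mixed pivalic anhydride (Et3N/LiCl) is a standard imide synthesis and leaves the primary bromide alone.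

Step 4
Reactants: 7 (4S)-4-benzyl-3-(7-bromoheptanoyl)-1,3-oxazolidin-2-one; 3 tert-butyl N-[(2S)-2-methyl-3-oxopropyl]carbamate
Product: 9 (4S)-4-benzyl-3-[(2S,3R,4S)-2-(5-bromopentyl)-5-[(tert-butoxycarbonyl)amino]-3-hydroxy-4-methylpentanoyl]-1,3-oxazolidin-2-one, via dibutylboron Z-enolate 8 (not isolated)
Conditions: Bu2BOTf, iPr2NEt, CH2Cl2, 0 °C; 3, −78 → 0 °C; pH 7 buffer, MeOH, H2O2
Reagents that add atoms: none
Why: Evans syn-aldol reaction: the Z-boron enolate adds through a closed chair (Zimmerman–Traxler) transition state on the enolate face away from the benzyl group, which sets C1 (2S here, the later 1R) and the temporary C2 carbinol under reagent control, while C3 comes unchanged from 3.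

Step 5
Reactants: 9 the aldol adduct
Product: 10 (4S)-4-benzyl-3-[(2S,3R,4S)-2-(5-bromopentyl)-5-[(tert-butoxycarbonyl)amino]-3-[(tert-butyldimethylsilyl)oxy]-4-methylpentanoyl]-1,3-oxazolidin-2-one
Conditions: TBSOTf (1.3 equiv), 2,6-lutidine, CH2Cl2, −78 °C
Reagents that add atoms: tert-butyldimethylsilyl triflate, CC(C)(C)[Si](C)(C)OS(=O)(=O)C(F)(F)F
Why: Silyl triflate silylation of the hindered carbinol at −78 °C is faster than attack on the carbamate and blocks retro-aldol and elimination pathways in the later basic steps.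

Step 6
Reactants: 10 the silylated imide
Product: 11 tert-butyl N-[(2S,3R,4R)-9-bromo-3-[(tert-butyldimethylsilyl)oxy]-4-(hydroxymethyl)-2-methylnonyl]carbamate
Conditions: LiBH4, MeOH (1 equiv), THF, 0 °C
Reagents that add atoms: none
Why: Reductive cleavage of the N-acyloxazolidinone by hydride attack at the exocyclic carbonyl gives the primary alcohol without epimerization at C1, and the bromide, carbamate and silyl ether should tolerate LiBH4 at 0 °C.

Step 7
Reactants: 11 the bromo alcohol; 12 triethyl phosphonoacetate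
Product: 14 ethyl (8R,9R,10S)-11-[(tert-butoxycarbonyl)amino]-9-[(tert-butyldimethylsilyl)oxy]-2-(diethoxyphosphoryl)-8-(hydroxymethyl)-10-methylundecanoate (both C2 epimers), via sodium phosphonoacetate 13 (not isolated)
Conditions: 12 (3 equiv), NaH (2.8 equiv), DMF, 0 °C; then 11, NaI (cat.), 50 °C
Reagents that add atoms: none
Why: SN2 alkylation of the stabilized phosphonoacetate carbanion (iodide catalysis) puts C9 and C8 in place; the carbanion is too weak a base to deprotonate the hydroxyl or carbamate, and the new phosphonate-bearing center is lost in step 9.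

Step 8
Reactants: 14 the hydroxy phosphonate
Product: 15 ethyl (8S,9R,10S)-11-[(tert-butoxycarbonyl)amino]-9-[(tert-butyldimethylsilyl)oxy]-2-(diethoxyphosphoryl)-8-formyl-10-methylundecanoate (both C2 epimers)
Conditions: Dess–Martin periodinane, CH2Cl2, 0 °C → rt
Reagents that add atoms: none
Why: Dess–Martin oxidation delivers the aldehyde under non-basic conditions, so C1 keeps its configuration and the aldehyde meets the phosphonate only under the dilution of step 9.

Step 9
Reactants: 15 the aldehyde–phosphonate monomer (two molecules)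
Product: 17 diethyl (1E,3R,9E,11R)-3,11-bis[(1S,2S)-3-[(tert-butoxycarbonyl)amino]-1-[(tert-butyldimethylsilyl)oxy]-2-methylpropyl]cyclohexadeca-1,9-diene-1,9-dicarboxylate, via linear seco-dimer 16 (not isolated)
Conditions: LiCl, DBU, MeCN, slow addition of 15 to 0.005 M, rt
Reagents that add atoms: none
Why: Horner–Wadsworth–Emmons olefination under Masamune–Roush conditions: intermolecular head-to-tail coupling gives 16, whose ring closure to the unstrained 16-membered ring should outrun the medium-ring closure open to the monomer, and α-alkyl phosphonoacetates give the E enoate (ester trans to C1), the geometry the diene needs.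

Step 10
Reactants: 17 the macrocyclic bis-enoate
Product: 18 [(1E,3R,9E,11R)-3,11-bis[(1S,2S)-3-[(tert-butoxycarbonyl)amino]-1-[(tert-butyldimethylsilyl)oxy]-2-methylpropyl]cyclohexadeca-1,9-diene-1,9-diyl]dimethanol
Conditions: iBu2AlH (excess), CH2Cl2, −78 °C; Rochelle salt work-up
Reagents that add atoms: none
Why: 1,2-Reduction of the α,β-unsaturated esters to allylic alcohols with iBu2AlH at −78 °C leaves carbamates and silyl ethers intact and keeps the alkene geometry.

Step 11
Reactants: 18 the bis(allylic alcohol)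
Product: 19 (1E,3R,9E,11R)-3,11-bis[(1S,2S)-3-[(tert-butoxycarbonyl)amino]-1-[(tert-butyldimethylsilyl)oxy]-2-methylpropyl]cyclohexadeca-1,9-diene-1,9-dicarbaldehyde
Conditions: MnO2 (activated, excess), CH2Cl2, rt
Reagents that add atoms: none
Why: MnO2 oxidizes allylic alcohols selectively to the enals without touching the alkene geometry or the C1 center.

Step 12
Reactants: 19 the bis-enal
Product: 20 (1E,3R,9E,11R)-3,11-bis[(1S,2S)-3-[(tert-butoxycarbonyl)amino]-1-[(tert-butyldimethylsilyl)oxy]-2-methylpropyl]-1,9-diethenylcyclohexadeca-1,9-diene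
Conditions: Ph3PCH3Br, KN(SiMe3)2 (excess), THF, 0 °C
Reagents that add atoms: methyltriphenylphosphonium bromide, C[P+](c1ccccc1)(c1ccccc1)c1ccccc1.[Br-]
Why: Wittig methylenation of the unhindered enal carbonyls installs C7 and completes the two C7=C8–C9=C9a dienes; excess ylide makes up for the acidic carbamate N–H groups.

Step 13
Reactants: 20 the bis-Boc bis-diene
Product: 22 (1E,3R,9E,11R)-3,11-bis[(1S,2S)-3-amino-1-[(tert-butyldimethylsilyl)oxy]-2-methylpropyl]-1,9-diethenylcyclohexadeca-1,9-diene, via bis(trimethylsilyl carbamate) 21 (not isolated)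
Conditions: TMSOTf, 2,6-lutidine, CH2Cl2, 0 °C; then MeOH; aq. NaHCO3
Reagents that add atoms: none
Why: Silyl-triflate-mediated Boc cleavage (loss of 2-methylpropene, then methanolysis and decarboxylation of the silyl carbamate) under lutidine buffering avoids protic acid that could protonate the dienes and keeps the silyl ethers.

Step 14
Reactants: 22 the macrocyclic bis(dienylamine)
Product: 24 C2-symmetric pentacycle in which ring M is fused to two 1,3,4,6,7,9a-hexahydro-2H-quinolizines (C8=C9 double bond; each half (1R,2R,3S,9aS), 2-OTBS, 3-methyl), via bis(methyleneiminium) salt 23 (not isolated)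
Conditions: CH2O (37% aq., 10 equiv), CF3CO2H (2.2 equiv), THF–H2O, 0.01 M, 55 °C; aq. NaHCO3
Reagents that add atoms: formaldehyde, C=O
Why: Each primary ammonium group condenses with formaldehyde to an N-protonated methyleneiminium ion (23), a strong 2π partner that adds across the tethered C7=C8–C9=C9a diene in a concerted, asynchronous [4+2] process in which C6–C7 bonding leads and N5–C9a bonding follows; the closest known reaction type is the aza-Diels–Alder reaction of dienylamine salts with aqueous formaldehyde under Mannich conditions, which gives quinolizidines when the tether has four atoms. Ring B closes as the six-membered cycloadduct ring through the C6–C7 and N5–C9a bonds, and ring A closes at the same time through the N5–C9a bond as a 6-exo closure across the tether C4–C3–C2–C1 in a chair-like transition state. The only new stereocenter, C9a, is controlled by C1: allylic A(1,3) strain with the C9 pentamethylene arm, which is cis to C1 on the C9=C9a bond, holds H1 in the diene plane, so N5 is delivered to the diene face that carries C2 with the C1 arm, the C2 silyloxy group and the C3 methyl group all equatorial, and H1 and H9a end up trans. The step needs this π-facial selectivity, reaction of each iminium ion with its own diene instead of intermolecular addition (secured by dilution and the six-membered tether), and C6-to-C7 regiochemistry (C7 is the only diene terminus within reach of C6 once N5 is tied to C9a). Both halves react independently, each under control of its own C1 center, so the C2 symmetry is carried through. The tertiary amine formed cannot condense with formaldehyde again, which ends the sequence.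

Step 15
Reactants: 24 the bis(8,9-dehydroquinolizidine)
Product: 25 the bis(2-O-TBS) ether of the saturated diol, each half (1R,2R,3S,9S,9aR)
Conditions: H2 (3 atm), PtO2, AcOH, rt
Reagents that add atoms: none
Why: Heterogeneous syn-hydrogenation of the trisubstituted C8=C9 bond of the ammonium acetate: allylic strain between the C9 arm and C1 tilts ring A onto one face of ring B, so hydrogen should add to C9 from the face of H9a, which makes H9 cis to H9a (9S) and puts the C9 arm axial, clear of the equatorial C1 arm.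

Step 16
Reactants: 25 the bis-silyl ether
Product: 26 the diol, the target with each C2 carbonyl replaced by a (2R)-carbinol
Conditions: HCl (3 M in MeOH), 40 °C; aq. K2CO3
Reagents that add atoms: none
Why: Acid-mediated methanolysis of the two secondary silyl ethers; the protonated amines are inert under these conditions.

Step 17
Reactants: 26 the diol
Product: 27 the target, CNP0268544.6, (1R,3S,9S,9aR) in both halves
Conditions: (COCl)2, DMSO, CH2Cl2, −78 °C; Et3N, −78 → 0 °C
Reagents that add atoms: none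
Why: Swern oxidation of the two equatorial C2 carbinols; C1 and C3 already carry their substituents equatorial, the arrangement that enolization under Et3N would favour anyway, so the α-centers should not drift.

## Compound list

1 | (2S)-3-[(tert-butoxycarbonyl)amino]-2-methylpropanoic acid | C[C@H](C(=O)O)CNC(=O)OC(C)(C)C | starting material
2 | tert-butyl N-[(2S)-3-hydroxy-2-methylpropyl]carbamate | C[C@H](CO)CNC(=O)OC(C)(C)C | intermediate
3 | tert-butyl N-[(2S)-2-methyl-3-oxopropyl]carbamate | C[C@H](C=O)CNC(=O)OC(C)(C)C | intermediate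
4 | 7-bromoheptanoic acid | OC(=O)CCCCCCBr | starting material
5 | (4S)-4-benzyl-1,3-oxazolidin-2-one | O=C1OC[C@H](Cc2ccccc2)N1 | starting material
6 | 7-bromoheptanoic pivalic anhydride (not isolated) | CC(C)(C)C(=O)OC(=O)CCCCCCBr | intermediate
7 | (4S)-4-benzyl-3-(7-bromoheptanoyl)-1,3-oxazolidin-2-one | O=C1OC[C@H](Cc2ccccc2)N1C(=O)CCCCCCBr | intermediate
8 | dibutylboron Z-enolate of 7 (not isolated) | O=C1OC[C@H](Cc2ccccc2)N1/C(OB(CCCC)CCCC)=C/CCCCCBr | intermediate
9 | (4S)-4-benzyl-3-[(2S,3R,4S)-2-(5-bromopentyl)-5-[(tert-butoxycarbonyl)amino]-3-hydroxy-4-methylpentanoyl]-1,3-oxazolidin-2-one | O=C1OC[C@H](Cc2ccccc2)N1C(=O)[C@@H](CCCCCBr)[C@H](O)[C@@H](C)CNC(=O)OC(C)(C)C | intermediate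
10 | 3-O-TBS ether of 9, (2S,3R,4S) | O=C1OC[C@H](Cc2ccccc2)N1C(=O)[C@@H](CCCCCBr)[C@H](O[Si](C)(C)C(C)(C)C)[C@@H](C)CNC(=O)OC(C)(C)C | intermediate
11 | tert-butyl N-[(2S,3R,4R)-9-bromo-3-[(tert-butyldimethylsilyl)oxy]-4-(hydroxymethyl)-2-methylnonyl]carbamate | OC[C@@H](CCCCCBr)[C@H](O[Si](C)(C)C(C)(C)C)[C@@H](C)CNC(=O)OC(C)(C)C | intermediate
12 | triethyl phosphonoacetate | CCOC(=O)CP(=O)(OCC)OCC | starting material
13 | sodium salt of triethyl phosphonoacetate (not isolated) | CCOC(=O)[CH-]P(=O)(OCC)OCC.[Na+] | intermediate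
14 | ethyl (8R,9R,10S)-11-[(tert-butoxycarbonyl)amino]-9-[(tert-butyldimethylsilyl)oxy]-2-(diethoxyphosphoryl)-8-(hydroxymethyl)-10-methylundecanoate, C2 epimers | OC[C@@H](CCCCCC(C(=O)OCC)P(=O)(OCC)OCC)[C@H](O[Si](C)(C)C(C)(C)C)[C@@H](C)CNC(=O)OC(C)(C)C | intermediate
15 | ethyl (8S,9R,10S)-11-[(tert-butoxycarbonyl)amino]-9-[(tert-butyldimethylsilyl)oxy]-2-(diethoxyphosphoryl)-8-formyl-10-methylundecanoate, C2 epimers | O=C[C@@H](CCCCCC(C(=O)OCC)P(=O)(OCC)OCC)[C@H](O[Si](C)(C)C(C)(C)C)[C@@H](C)CNC(=O)OC(C)(C)C | intermediate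
16 | linear head-to-tail seco-dimer: aldehyde at one end, (E)-enoate in the middle, phosphonoacetate at the other end (not isolated) | O=C[C@@H](CCCCC/C(C(=O)OCC)=C\[C@H]([C@H](O[Si](C)(C)C(C)(C)C)[C@@H](C)CNC(=O)OC(C)(C)C)CCCCCC(C(=O)OCC)P(=O)(OCC)OCC)[C@H](O[Si](C)(C)C(C)(C)C)[C@@H](C)CNC(=O)OC(C)(C)C | intermediate
17 | diethyl (1E,3R,9E,11R)-3,11-bis[(1S,2S)-3-[(tert-butoxycarbonyl)amino]-1-[(tert-butyldimethylsilyl)oxy]-2-methylpropyl]cyclohexadeca-1,9-diene-1,9-dicarboxylate | C1CCCC/C(C(=O)OCC)=C\[C@H]([C@H](O[Si](C)(C)C(C)(C)C)[C@@H](C)CNC(=O)OC(C)(C)C)CCCCC/C(C(=O)OCC)=C\[C@@H]1[C@H](O[Si](C)(C)C(C)(C)C)[C@@H](C)CNC(=O)OC(C)(C)C | intermediate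
18 | bis(allylic alcohol): 17 with each CO2Et replaced by CH2OH, (1E,3R,9E,11R) | C1CCCC/C(CO)=C\[C@H]([C@H](O[Si](C)(C)C(C)(C)C)[C@@H](C)CNC(=O)OC(C)(C)C)CCCCC/C(CO)=C\[C@@H]1[C@H](O[Si](C)(C)C(C)(C)C)[C@@H](C)CNC(=O)OC(C)(C)C | intermediate
19 | bis-enal: 17 with each CO2Et replaced by CHO, (1E,3R,9E,11R) | C1CCCC/C(C=O)=C\[C@H]([C@H](O[Si](C)(C)C(C)(C)C)[C@@H](C)CNC(=O)OC(C)(C)C)CCCCC/C(C=O)=C\[C@@H]1[C@H](O[Si](C)(C)C(C)(C)C)[C@@H](C)CNC(=O)OC(C)(C)C | intermediate
20 | (1E,3R,9E,11R)-3,11-bis[(1S,2S)-3-[(tert-butoxycarbonyl)amino]-1-[(tert-butyldimethylsilyl)oxy]-2-methylpropyl]-1,9-diethenylcyclohexadeca-1,9-diene | C1CCCC/C(C=C)=C\[C@H]([C@H](O[Si](C)(C)C(C)(C)C)[C@@H](C)CNC(=O)OC(C)(C)C)CCCCC/C(C=C)=C\[C@@H]1[C@H](O[Si](C)(C)C(C)(C)C)[C@@H](C)CNC(=O)OC(C)(C)C | intermediate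
21 | bis(trimethylsilyl carbamate) of 22 (not isolated) | C1CCCC/C(C=C)=C\[C@H]([C@H](O[Si](C)(C)C(C)(C)C)[C@@H](C)CNC(=O)O[Si](C)(C)C)CCCCC/C(C=C)=C\[C@@H]1[C@H](O[Si](C)(C)C(C)(C)C)[C@@H](C)CNC(=O)O[Si](C)(C)C | intermediate
22 | (1E,3R,9E,11R)-3,11-bis[(1S,2S)-3-amino-1-[(tert-butyldimethylsilyl)oxy]-2-methylpropyl]-1,9-diethenylcyclohexadeca-1,9-diene | C1CCCC/C(C=C)=C\[C@H]([C@H](O[Si](C)(C)C(C)(C)C)[C@@H](C)CN)CCCCC/C(C=C)=C\[C@@H]1[C@H](O[Si](C)(C)C(C)(C)C)[C@@H](C)CN | intermediate
23 | bis(N-methyleneammonium) bis(trifluoroacetate) of 22 (not isolated) | C1CCCC/C(C=C)=C\[C@H]([C@H](O[Si](C)(C)C(C)(C)C)[C@@H](C)C[NH+]=C)CCCCC/C(C=C)=C\[C@@H]1[C@H](O[Si](C)(C)C(C)(C)C)[C@@H](C)C[NH+]=C.[O-]C(=O)C(F)(F)F.[O-]C(=O)C(F)(F)F | intermediate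
24 | double cycloadduct: bis(8,9-dehydroquinolizidine), each half (1R,2R,3S,9aS), 2-OTBS | C[C@H]1CN2CCC=C3CCCCC[C@H]4[C@H](O[Si](C)(C)C(C)(C)C)[C@@H](C)CN5CCC=C(CCCCC[C@@H]([C@@H]1O[Si](C)(C)C(C)(C)C)[C@@H]32)[C@H]45 | intermediate
25 | saturated bis-silyl ether, each half (1R,2R,3S,9S,9aR) | C[C@H]1CN2CCC[C@@H]3CCCCC[C@H]4[C@H](O[Si](C)(C)C(C)(C)C)[C@@H](C)CN5CCC[C@H](CCCCC[C@@H]([C@@H]1O[Si](C)(C)C(C)(C)C)[C@@H]32)[C@H]45 | intermediate
26 | diol, each half (1R,2R,3S,9S,9aR) | C[C@H]1CN2CCC[C@@H]3CCCCC[C@H]4[C@H](O)[C@@H](C)CN5CCC[C@H](CCCCC[C@@H]([C@@H]1O)[C@@H]32)[C@H]45 | intermediate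
27 | CNP0268544.6, each half (1R,3S,9S,9aR) | C[C@H]1CN2CCC[C@@H]3CCCCC[C@H]4C(=O)[C@@H](C)CN5CCC[C@H](CCCCC[C@@H](C1=O)[C@@H]32)[C@H]45 | target

## Step count and risks

Total step count: 17. Longest linear sequence: 16 steps (1 to 27 through steps 1, 2 and 4–17).

Steps most likely to fail:

1. Step 14. The unactivated diene may add too slowly to the iminium ion in the mixed aqueous medium, so that hydrolysis, oligomerization through intermolecular addition or incomplete facial control take over. The fallback sets out from 19 and builds ring B by a Mannich closure of the same C6–C7 bond instead of a cycloaddition. MeMgBr (THF, −78 °C) should give the bis(methyl carbinol) F1, and Dess–Martin oxidation the bis(methyl enone) F2. Boc removal (CF3CO2H, CH2Cl2, which an enone tolerates) and neutralization should let each amine close ring A by 6-exo aza-Michael addition at C9a, giving the bis-piperidine F3. Aqueous CH2O in AcOH should then close ring B by intramolecular Mannich reaction of the methyl ketone enol carbon C7 on the N5=C6 iminium ion, giving the bis(8-oxoquinolizidine) F4, in which C9 and C9a can equilibrate by enolization and retro-Michael addition to the arrangement with the C9 arm axial. Dithioketalization (ethane-1,2-dithiol, BF3·OEt2) to the bis-dithiolane F5 and desulfurization with Raney Ni bring the sequence back to the route at 25.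

2. Step 9. Oligomerization or medium-ring closure of the monomer may compete with head-to-tail cyclodimerization, and E selectivity may erode. The fallback sets out from 11 and 14 and assembles the ring one bond at a time. Dess–Martin oxidation of 11 should give the bromo aldehyde F6. Intermolecular Horner–Wadsworth–Emmons coupling of 14 with F6 (LiCl, DBU, MeCN) should give the linear bromo alcohol enoate F7. Alkylation of the sodium salt of 12 with F7 should give the hydroxy phosphonate F8. Dess–Martin oxidation of F8 gives 16 as an isolated compound, which is ring-closed under high dilution, so the route is rejoined at 17.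

3. Step 15. Facial selectivity in the delivery of hydrogen to C9 may be poor. The fallback sets out from 24 and sets C9 by equilibration instead of by facial addition. Hydroboration–oxidation (BH3·THF, then NaOH, H2O2) should give the bis(C8 alcohol) F9. Swern oxidation gives the bis(8-oxoquinolizidine) F4, in which C9 is epimerized to the axial arrangement with DBU. Dithioketalization to the bis-dithiolane F5 and Raney Ni desulfurization rejoin the route at 25.

Further compounds
F1 | step 14 | bis(methyl carbinol), 19 with each CHO replaced by CH(OH)CH3, carbinol epimers | C1CCCC/C(C(C)O)=C\[C@H]([C@H](O[Si](C)(C)C(C)(C)C)[C@@H](C)CNC(=O)OC(C)(C)C)CCCCC/C(C(C)O)=C\[C@@H]1[C@H](O[Si](C)(C)C(C)(C)C)[C@@H](C)CNC(=O)OC(C)(C)C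
F2 | step 14 | bis(methyl enone), 19 with each CHO replaced by COCH3 | C1CCCC/C(C(C)=O)=C\[C@H]([C@H](O[Si](C)(C)C(C)(C)C)[C@@H](C)CNC(=O)OC(C)(C)C)CCCCC/C(C(C)=O)=C\[C@@H]1[C@H](O[Si](C)(C)C(C)(C)C)[C@@H](C)CNC(=O)OC(C)(C)C
F3 | step 14 | bis-piperidine from double aza-Michael closure of ring A, acetyl-bearing C9 unassigned | C[C@H]1CN[C@H](C(C(C)=O)CCCCC[C@H]2[C@H](O[Si](C)(C)C(C)(C)C)[C@@H](C)CN[C@@H]2C(C(C)=O)CCCCC3)[C@@H]3[C@@H]1O[Si](C)(C)C(C)(C)C
F4 | step 14 | bis(8-oxoquinolizidine) bis-silyl ether, 25 with a carbonyl at each C8 | C[C@H]1CN2CCC(=O)[C@@H]3CCCCC[C@H]4[C@H](O[Si](C)(C)C(C)(C)C)[C@@H](C)CN5CCC(=O)[C@H](CCCCC[C@@H]([C@@H]1O[Si](C)(C)C(C)(C)C)[C@@H]32)[C@H]45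
F5 | step 14 | bis(1,3-dithiolane) of F4 at each C8 | C[C@H]1CN2CCC6(SCCS6)[C@@H]3CCCCC[C@H]4[C@H](O[Si](C)(C)C(C)(C)C)[C@@H](C)CN5CCC7(SCCS7)[C@H](CCCCC[C@@H]([C@@H]1O[Si](C)(C)C(C)(C)C)[C@@H]32)[C@H]45
F6 | step 9 | bromo aldehyde, 11 with CH2OH oxidized to CHO | O=C[C@@H](CCCCCBr)[C@H](O[Si](C)(C)C(C)(C)C)[C@@H](C)CNC(=O)OC(C)(C)C
F7 | step 9 | linear bromo alcohol (E)-enoate | OC[C@@H](CCCCC/C(C(=O)OCC)=C\[C@H]([C@H](O[Si](C)(C)C(C)(C)C)[C@@H](C)CNC(=O)OC(C)(C)C)CCCCCBr)[C@H](O[Si](C)(C)C(C)(C)C)[C@@H](C)CNC(=O)OC(C)(C)C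
F8 | step 9 | linear hydroxy phosphonate (E)-enoate | OC[C@@H](CCCCC/C(C(=O)OCC)=C\[C@H]([C@H](O[Si](C)(C)C(C)(C)C)[C@@H](C)CNC(=O)OC(C)(C)C)CCCCCC(C(=O)OCC)P(=O)(OCC)OCC)[C@H](O[Si](C)(C)C(C)(C)C)[C@@H](C)CNC(=O)OC(C)(C)C
F9 | step 15 | bis(C8 alcohol) from hydroboration of 24, C8 and C9 unassigned | C[C@H]1CN2CCC(O)C3CCCCC[C@H]4[C@H](O[Si](C)(C)C(C)(C)C)[C@@H](C)CN5CCC(O)C(CCCCC[C@@H]([C@@H]1O[Si](C)(C)C(C)(C)C)[C@@H]32)[C@H]45
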